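**Retrosynthetic overview**
- Ring labels: phenanthrene rings A (OMe), B (central) and C (Cl, OH); ring D is the non-fused chlorophenol on phenanthrene C6; ring E is the 4-hydroxyphenyl ring.
- Last ring (12-membered macrocycle): the C4(ring C)–C(ortho to OH, ring E) biaryl bond, made by aerobic oxidative phenol coupling, the bond type that joins the bibenzyl halves of liverwort bis(bibenzyl)s.
- Before it, ring B: the C4a–C4b bond, made by oxidative 6π-photocyclisation of an open-chain stilbene, so that no alkene is left when phenoxyl radicals are generated.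
- The stilbene is assembled without protecting groups from four cheap arenes: Suzuki (ring A–ring D), double Wittig methylenation, site-selective Heck (ring A–CH=CH–ring C), hydroboration/B-alkyl Suzuki (ring D–CH2CH2–ring E).
- Both chlorines, the methyl ether and all three phenols come in with the building blocks; ring order: ring B (step 6), then the macrocycle (step 7).

Assumption: the SMILES carries no stereodescriptor and the molecule has no stereocentre, so the target is taken as the constitution drawn; if a biaryl axis is configurationally stable, this route gives it as the racemate.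

**Step 1**
Reactants: 1 2-bromo-3-hydroxybenzaldehyde
Product: 2 2-bromo-6-chloro-3-hydroxybenzaldehyde
Conditions: NCS (1.05 equiv), p-TsOH·H2O (10 mol %), MeCN, 0 °C → rt
Reagents that add atoms: N-chlorosuccinimide, O=C1CCC(=O)N1Cl
Why: Electrophilic aromatic chlorination goes para to the OH group (C6), because C2 is blocked by Br and C4 (para to the formyl group) is the least reactive open site, as in the halogenation of 3-hydroxybenzaldehyde itself.

**Step 2**
Reactants: 2 2-bromo-6-chloro-3-hydroxybenzaldehyde; 3 (4-formyl-2-methoxyphenyl)boronic acid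
Product: 4 6-chloro-2-(4-formyl-2-methoxyphenyl)-3-hydroxybenzaldehyde
Conditions: Pd(PPh3)4 (5 mol %), K2CO3 (3 equiv), 1,4-dioxane/H2O (4:1), 90 °C
Reagents that add atoms: none
Why: Suzuki–Miyaura coupling: the C–Br bond, activated by the ortho-formyl group, adds to zerovalent palladium much faster than C–Cl with a triphenylphosphine catalyst, and the free phenol and both aldehydes tolerate aqueous carbonate.

**Step 3**
Reactants: 4 6-chloro-2-(4-formyl-2-methoxyphenyl)-3-hydroxybenzaldehyde
Product: 5 4-chloro-3-ethenyl-2-(4-ethenyl-2-methoxyphenyl)phenol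
Conditions: Ph3PCH3Br (3.5 equiv), KOt-Bu (3.4 equiv), THF, 0 °C → rt
Reagents that add atoms: methyltriphenylphosphonium bromide, C[P+](c1ccccc1)(c1ccccc1)c1ccccc1.[Br-]
Why: Wittig methylenation: the small unstabilised ylide converts both aldehydes, including the di-ortho-substituted one, after one equivalent has deprotonated the phenol.

**Step 4**
Reactants: 5 4-chloro-3-ethenyl-2-(4-ethenyl-2-methoxyphenyl)phenol; 6 2-chloro-4-iodophenol
Product: 7 4-chloro-2-{4-[(E)-2-(3-chloro-4-hydroxyphenyl)ethenyl]-2-methoxyphenyl}-3-ethenylphenol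
Conditions: 6 (1.0 equiv), Pd(OAc)2 (5 mol %), Bu4NCl (1 equiv), NaHCO3 (2.5 equiv), DMF, 70 °C
Reagents that add atoms: none
Why: Mizoroki–Heck reaction under Jeffery conditions: aryl–palladium insertion is much faster at the open, conjugated ring A styrene than at the ring D vinyl group (twisted out of conjugation and screened by Cl and the biaryl), so one equivalent of iodide gives mainly the mono-(E)-stilbene; syn-insertion/syn-β-hydride elimination sets the E geometry.

**Step 5**
Reactants: 7 4-chloro-2-{4-[(E)-2-(3-chloro-4-hydroxyphenyl)ethenyl]-2-methoxyphenyl}-3-ethenylphenol; 8 4-iodophenol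
Product: 10 4-chloro-2-{4-[(E)-2-(3-chloro-4-hydroxyphenyl)ethenyl]-2-methoxyphenyl}-3-[2-(4-hydroxyphenyl)ethyl]phenol, via tris(9-BBN) adduct 9 (not isolated)
Conditions: 9-BBN dimer (1.8 equiv), THF, 0 → 50 °C; then 8 (1.3 equiv), PdCl2(dppf) (5 mol %), 3 M aq. K3PO4, DMF, 60 °C
Reagents that add atoms: none
Why: Anti-Markovnikov hydroboration with 9-BBN touches only the terminal vinyl group (the trans-stilbene is inert; the phenols are carried as borinates), and the B-alkyl Suzuki–Miyaura coupling with the aryl iodide then forms the CH2CH2 bridge while the aryl chlorides stay.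

**Step 6**
Reactants: 10 4-chloro-2-{4-[(E)-2-(3-chloro-4-hydroxyphenyl)ethenyl]-2-methoxyphenyl}-3-[2-(4-hydroxyphenyl)ethyl]phenol
Product: 13 2-chloro-6-{3-chloro-6-hydroxy-2-[2-(4-hydroxyphenyl)ethyl]phenyl}-7-methoxyphenanthren-3-ol, via Z-stilbene 11 (not isolated), via trans-4a,4b-dihydrophenanthrene 12 (not isolated)
Conditions: hν (medium-pressure Hg lamp, Pyrex, λ > 300 nm), TEMPO (2.5 equiv), toluene/MeCN (4:1), 2 mM, Ar, rt
Reagents that add atoms: none
Why: Mallory photocyclisation: E→Z isomerisation, conrotatory 6π-electrocyclisation to the trans-dihydrophenanthrene and hydrogen abstraction by TEMPO (chosen over iodine so the electron-rich phenanthrenol is not iodinated); both 3,4-disubstituted rings close at their unhindered ortho carbons, away from Cl and OMe, which gives the 2-chloro-3-hydroxy/6-aryl-7-methoxy pattern.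

**Step 7**
Reactants: 13 2-chloro-6-{3-chloro-6-hydroxy-2-[2-(4-hydroxyphenyl)ethyl]phenyl}-7-methoxyphenanthren-3-ol
Product: 14 CNP0310669.0, i.e. 13 with a new bond between phenanthrene C4 and the ring E carbon ortho to OH (12-membered ring)
Conditions: [Cu(OH)(TMEDA)]2Cl2 (30 mol %), O2 (1 atm), MeCN/CH2Cl2 (1:1), rt, syringe-pump addition to 0.5 mM
Reagents that add atoms: none
Why: Proposed new method: macrocyclising oxidative phenol coupling, in which the divalent copper–diamine catalyst oxidises the most electron-rich phenol (the 3-phenanthrenol), whose radical is centred on C4 (the naphthol-α-type carbon; the other ortho carbon carries Cl), this carbon is attacked intramolecularly by one of the two equivalent open ortho carbons of the para-blocked ring E phenol, tautomerisation gives the biaryl and O2 turns the catalyst over; the closest known reaction types are the aerobic copper–TMEDA coupling of 2-naphthols and copper-mediated phenol–phenol biaryl macrocyclisation.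

**Compound list**
1 | 2-bromo-3-hydroxybenzaldehyde | O=Cc1cccc(O)c1Br | starting material
2 | 2-bromo-6-chloro-3-hydroxybenzaldehyde | O=Cc1c(Cl)ccc(O)c1Br | intermediate
3 | (4-formyl-2-methoxyphenyl)boronic acid | COc1cc(C=O)ccc1B(O)O | starting material
4 | 6-chloro-2-(4-formyl-2-methoxyphenyl)-3-hydroxybenzaldehyde | COc1cc(C=O)ccc1-c1c(O)ccc(Cl)c1C=O | intermediate
5 | 4-chloro-3-ethenyl-2-(4-ethenyl-2-methoxyphenyl)phenol | COc1cc(C=C)ccc1-c1c(O)ccc(Cl)c1C=C | intermediate
6 | 2-chloro-4-iodophenol | Oc1ccc(I)cc1Cl | starting material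
7 | 4-chloro-2-{4-[(E)-2-(3-chloro-4-hydroxyphenyl)ethenyl]-2-methoxyphenyl}-3-ethenylphenol | COc1cc(/C=C/c2ccc(O)c(Cl)c2)ccc1-c1c(O)ccc(Cl)c1C=C | intermediate
8 | 4-iodophenol | Oc1ccc(I)cc1 | starting material
9 | tris(9-BBN) adduct of 7 (ring D CH2CH2–B(9-BBN); both phenols as O–B(9-BBN) borinates; not isolated) | COc1cc(/C=C/c2ccc(OB3C4CCCC3CCC4)c(Cl)c2)ccc1-c1c(OB2C3CCCC2CCC3)ccc(Cl)c1CCB1C2CCCC1CCC2 | intermediate
10 | 4-chloro-2-{4-[(E)-2-(3-chloro-4-hydroxyphenyl)ethenyl]-2-methoxyphenyl}-3-[2-(4-hydroxyphenyl)ethyl]phenol | COc1cc(/C=C/c2ccc(O)c(Cl)c2)ccc1-c1c(O)ccc(Cl)c1CCc1ccc(O)cc1 | intermediate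
11 | Z-isomer of 10 (Z-stilbene; not isolated) | COc1cc(/C=C\c2ccc(O)c(Cl)c2)ccc1-c1c(O)ccc(Cl)c1CCc1ccc(O)cc1 | intermediate
12 | trans-2-chloro-6-{3-chloro-6-hydroxy-2-[2-(4-hydroxyphenyl)ethyl]phenyl}-7-methoxy-4a,4b-dihydrophenanthren-3-ol (racemic; 4a-H and 4b-H on opposite faces; not isolated) | COC1=CC2=CC=C3C=C(Cl)C(O)=C[C@H]3[C@@H]2C=C1-c1c(O)ccc(Cl)c1CCc1ccc(O)cc1 | intermediate
13 | 2-chloro-6-{3-chloro-6-hydroxy-2-[2-(4-hydroxyphenyl)ethyl]phenyl}-7-methoxyphenanthren-3-ol | COc1cc2ccc3cc(Cl)c(O)cc3c2cc1-c1c(O)ccc(Cl)c1CCc1ccc(O)cc1 | intermediate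
14 | CNP0310669.0: 2-chloro-7-methoxyphenanthren-3-ol bridged from C4 (to C3 of the 4-hydroxyphenyl ring E) to C6 (to C2 of the 4-chloro-1-hydroxyphenyl ring D), rings D and E joined by CH2CH2 | COc1cc2ccc3cc(Cl)c(O)c4c3c2cc1-c1c(O)ccc(Cl)c1CCc1ccc(O)c-4c1 | target

**Totals**
Total step count: 7. Longest linear sequence: 7 (fully linear from 1).

**Steps most likely to fail and their fallbacks**

Step 7 (oxidative macrocyclisation). The ring is closed at a bay position of a rigid phenanthrene; C–O coupling, ortho–para coupling to a spiro-dienone, quinone formation or oligomers may win. Fallback, from 13 back to 14: replace the radical coupling by a halide-directed closure. N-Iodosuccinimide (1.0 equiv, MeCN/CH2Cl2, −40 °C) iodinates the most nucleophilic carbon, C4 of the phenanthrenol, to give 2-chloro-6-{3-chloro-6-hydroxy-2-[2-(4-hydroxyphenyl)ethyl]phenyl}-4-iodo-7-methoxyphenanthren-3-ol F1. An intramolecular palladium-catalysed C-arylation of the ring E phenoxide at its ortho carbon (Pd(OAc)2, PCy3·HBF4, Cs2CO3, DMA, 110 °C, 1 mM) then closes the same bond and gives 14.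

Step 4 (site-selective Heck). The two vinyl groups of 5 may not be told apart well enough, giving bis-arylation or the wrong regioisomer. Fallback, from 4 back to 7: make the choice at the aldehyde stage with a bulky ylide instead. Commercial 3-chloro-4-hydroxybenzyl alcohol and PPh3·HBr (MeCN, reflux) give (3-chloro-4-hydroxybenzyl)triphenylphosphonium bromide F2. F2 with KOt-Bu (THF, −40 °C → rt) olefinates only the open ring A aldehyde of 4, giving 6-chloro-2-{4-[2-(3-chloro-4-hydroxyphenyl)ethenyl]-2-methoxyphenyl}-3-hydroxybenzaldehyde F3 as an E/Z mixture. Methylenation of the remaining hindered aldehyde (Ph3PCH3Br, KOt-Bu, THF) gives 7 together with its Z-isomer F4. Both are carried into step 5, where F4 gives 11, the Z-stilbene that step 6 passes through anyway.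

Step 6 (photocyclisation with three free phenols). Phenol photo-oxidation, incomplete regiocontrol or slow oxidation of 12 may lower the yield. Fallback, from 10 back to 13: a protect–cyclise–deprotect sequence. Ac2O/pyridine gives the triacetate F5 of 10. Irradiation with I2 (1.1 equiv) and propylene oxide in toluene gives the phenanthrene triacetate F6 (the triacetate of 13). K2CO3/MeOH at rt then frees 13.

**Further compounds**
F1 | step 7 | 2-chloro-6-{3-chloro-6-hydroxy-2-[2-(4-hydroxyphenyl)ethyl]phenyl}-4-iodo-7-methoxyphenanthren-3-ol | COc1cc2ccc3cc(Cl)c(O)c(I)c3c2cc1-c1c(O)ccc(Cl)c1CCc1ccc(O)cc1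
F2 | step 4 | (3-chloro-4-hydroxybenzyl)triphenylphosphonium bromide | Oc1ccc(C[P+](c2ccccc2)(c2ccccc2)c2ccccc2)cc1Cl.[Br-]
F3 | step 4 | 6-chloro-2-{4-[2-(3-chloro-4-hydroxyphenyl)ethenyl]-2-methoxyphenyl}-3-hydroxybenzaldehyde (E/Z mixture) | COc1cc(C=Cc2ccc(O)c(Cl)c2)ccc1-c1c(O)ccc(Cl)c1C=O
F4 | step 4 | 4-chloro-2-{4-[(Z)-2-(3-chloro-4-hydroxyphenyl)ethenyl]-2-methoxyphenyl}-3-ethenylphenol | COc1cc(/C=C\c2ccc(O)c(Cl)c2)ccc1-c1c(O)ccc(Cl)c1C=C
F5 | step 6 | triacetate of 10 | COc1cc(/C=C/c2ccc(OC(C)=O)c(Cl)c2)ccc1-c1c(OC(C)=O)ccc(Cl)c1CCc1ccc(OC(C)=O)cc1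
F6 | step 6 | triacetate of 13 | COc1cc2ccc3cc(Cl)c(OC(C)=O)cc3c2cc1-c1c(OC(C)=O)ccc(Cl)c1CCc1ccc(OC(C)=O)cc1
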